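## Retrosynthetic overview

1. The target consists of three 8-methoxynaphthalen-1-ol units. Central unit B carries unit A (through A C4) at B C2 and unit C (through C C4) at B C4. The plan rests on the phenolic rings of A and C, that is the atoms C1(O)-C2-C3-C4(-B)-C4a-C8a of each outer naphthalene. Their 1-oxy-4-aryl pattern matches a 1-aryl-4-siloxycyclohexa-1,3-diene fused to an aryne.
2. Key disconnection: C1-C8a and C4-C4a in both A and C. Two molecules of 3-methoxybenzyne add to a bis(siloxydiene) carried by B, and each adduct then loses its CH2CH2 bridge as ethylene.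
3. The bis-diene comes from a twofold Suzuki-Miyaura coupling of the O-benzylated 2,4-dibromide of B with a commercial ketal-protected cyclohexenyl boronate, followed by ketal hydrolysis and soft enolisation.
4. Order of rings: B is bought as naphthalene-1,8-diol. The two carbocycles that become C1-C4 of A and C are attached next, the two anisole rings are fused on last, and aromatisation completes A and C.
5. End game: fluoride desilylation, then hydrogenolysis of the benzyl ether on B.

Key step: step 11

Assumption: the target SMILES carries no axial descriptor and neither biaryl axis has the ortho substitution needed for lasting configurational stability, so no atroposelective control is planned.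

## Route

Step 1
Reactants: 1 naphthalene-1,8-diol
Product: 2 8-methoxynaphthalen-1-ol
Conditions: MeI (1.05 equiv), K2CO3, acetone, reflux
Reagents that add atoms: iodomethane, CI
Why: Williamson etherification, in which K2CO3 forms only the monoanion stabilised by the peri hydrogen bond, and the product OH, tied to the new OMe, is much less acidic, so alkylation should stop at the monoether.

Step 2
Reactants: 2 8-methoxynaphthalen-1-ol
Product: 3 2,4-dibromo-8-methoxynaphthalen-1-ol
Conditions: NBS (2.05 equiv), MeCN, -20 to 0 °C, dark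
Reagents that add atoms: N-bromosuccinimide, O=C1CCC(=O)N1Br
Why: Electrophilic aromatic bromination, in which the free OH (made more electron-rich by its hydrogen bond to the peri OMe) directs to C4 and then C2 of its own ring, while C5 of the anisole ring is shielded by the peri bromine once C4 is substituted.

Step 3
Reactants: 3 2,4-dibromo-8-methoxynaphthalen-1-ol; 4 benzyl bromide
Product: 5 1-(benzyloxy)-2,4-dibromo-8-methoxynaphthalene
Conditions: K2CO3, DMF, 50 °C
Reagents that add atoms: none
Why: Williamson etherification of the acidified dibromonaphthol, giving a benzyl ether that should survive Pd catalysis, dilute acid, silyl triflate, n-BuLi at -78 °C and neutral heating.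

Step 4
Reactants: 5 1-(benzyloxy)-2,4-dibromo-8-methoxynaphthalene; 6 2-(1,4-dioxaspiro[4.5]dec-7-en-8-yl)-4,4,5,5-tetramethyl-1,3,2-dioxaborolane (2.5 equiv)
Product: 7 8,8'-[4-(benzyloxy)-5-methoxynaphthalene-1,3-diyl]bis(1,4-dioxaspiro[4.5]dec-7-ene)
Conditions: Pd(dppf)Cl2 (5 mol %), K2CO3, 1,4-dioxane-H2O, 90 °C
Reagents that add atoms: none
Why: Twofold Suzuki-Miyaura coupling of aryl bromides with an alkenyl pinacol boronate, which installs both six-membered rings with the C=C already in place and avoids an ortho-lithiated benzyl ether and additions to an enolisable ketone.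

Step 5
Reactants: 7 8,8'-[4-(benzyloxy)-5-methoxynaphthalene-1,3-diyl]bis(1,4-dioxaspiro[4.5]dec-7-ene)
Product: 8 4,4'-[4-(benzyloxy)-5-methoxynaphthalene-1,3-diyl]bis(cyclohex-3-en-1-one)
Conditions: 1 M aq. HCl, THF, rt
Reagents that add atoms: water, O
Why: Mild acid-catalysed ketal hydrolysis, in which the trisubstituted aryl-bearing C=C should stay at C3-C4, as is usual for 4-arylcyclohex-3-enones.

Step 6
Reactants: 8 4,4'-[4-(benzyloxy)-5-methoxynaphthalene-1,3-diyl]bis(cyclohex-3-en-1-one)
Product: 9 1-(benzyloxy)-2,4-bis[4-(tert-butyldimethylsilyloxy)cyclohexa-1,3-dien-1-yl]-8-methoxynaphthalene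
Conditions: TBSOTf (2.6 equiv), Et3N (4 equiv), CH2Cl2, 0 °C; cold aq. NaHCO3, short basic alumina plug, Ar, used at once
Reagents that add atoms: tert-butyldimethylsilyl trifluoromethanesulfonate, CC(C)(C)[Si](C)(C)OS(=O)(=O)C(F)(F)F
Why: Soft enolisation with silyl triflate and amine, in which the O-silylated ketone loses the doubly activated (alpha and allylic) C2-H and should give the conjugated 1-siloxy-1,3-diene, which is also the thermodynamic isomer.

Step 7
Reactants: 10 3-methoxyphenol
Product: 11 1-methoxy-3-(methoxymethoxy)benzene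
Conditions: MOMCl, i-Pr2NEt, CH2Cl2, 0 °C to rt
Reagents that add atoms: chloromethyl methyl ether, COCCl
Why: O-alkylation of the phenol gives a MOM acetal that serves as protecting group and as a strong director for the next metalation.

Step 8
Reactants: 11 1-methoxy-3-(methoxymethoxy)benzene
Product: 13 2-iodo-1-methoxy-3-(methoxymethoxy)benzene, via 2-lithio-1-methoxy-3-(methoxymethoxy)benzene 12 (not isolated)
Conditions: n-BuLi, THF, 0 °C; then I2, -78 °C to rt
Reagents that add atoms: iodine, II
Why: Directed ortho-metalation, in which OMe and OMOM cooperate to direct lithiation to the carbon between them, followed by iodinolysis of the aryllithium.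

Step 9
Reactants: 13 2-iodo-1-methoxy-3-(methoxymethoxy)benzene
Product: 14 2-iodo-3-methoxyphenol
Conditions: conc. HCl (cat.), MeOH, 45 °C
Reagents that add atoms: none
Why: Acid-catalysed acetal exchange with methanol should remove the MOM group without touching the aryl iodide or the methyl ether.

Step 10
Reactants: 14 2-iodo-3-methoxyphenol
Product: 15 2-iodo-3-methoxyphenyl trifluoromethanesulfonate
Conditions: Tf2O, pyridine, CH2Cl2, 0 °C
Reagents that add atoms: trifluoromethanesulfonic anhydride, O=S(=O)(OS(=O)(=O)C(F)(F)F)C(F)(F)F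
Why: O-sulfonylation of the phenol places the leaving group next to the iodine, which gives an ortho-halo triflate aryne precursor that needs no fluoride.

Step 11
Reactants: 9 1-(benzyloxy)-2,4-bis[4-(tert-butyldimethylsilyloxy)cyclohexa-1,3-dien-1-yl]-8-methoxynaphthalene; 15 2-iodo-3-methoxyphenyl trifluoromethanesulfonate (3 equiv)
Product: 19 1-(benzyloxy)-2,4-bis[4-(tert-butyldimethylsilyloxy)-5-methoxynaphthalen-1-yl]-8-methoxynaphthalene, via 2-lithio-3-methoxyphenyl triflate 16 (not isolated), via 3-methoxybenzyne 17 (not isolated), via twofold ethano-bridged cycloadduct 18 (not isolated)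
Conditions: n-BuLi (2.9 equiv, slow addition to premixed 9 and 15), THF, -78 °C to rt; pH 7 buffer wash, solvent switch to 1,2,4-trichlorobenzene, 200 °C, Ar stream
Reagents that add atoms: none
Why: Iodine-lithium exchange on 15 is faster than any attack of n-BuLi on 9, and 16 loses LiOTf already at -78 °C to give 17, which the s-cis-locked, electron-rich siloxydienes trap in a concerted but asynchronous [4+2] cycloaddition; heating crude 18 then triggers a retro-[4+2] in which each CH2CH2 bridge leaves as ethylene, driven by aromatisation and gas loss and eased by the siloxy and aryl groups on the breaking bridgehead bonds. The closest known reaction type is the Diels-Alder addition of arynes to 1-oxygenated cyclohexa-1,3-dienes followed by Alder-Rickert extrusion of ethylene from the benzobicyclo[2.2.2]octadiene, run here twice on one substrate. Each of the two rings (C1, C2, C3, C4, C4a, C8a of A and of C) is closed by intermolecular [4+2] annulation, with C4-C4a and C1-C8a formed in the same event. The four bridgehead stereocentres of 18 arise without control as a mixture of diastereomers, which is harmless because all four carbons become sp2 when ethylene leaves, so 19 holds no stereocentre. Regioselectivity is the selectivity needed: the siloxy group pushes electron density to the remote, aryl-bearing diene terminus, which bonds first to the more electrophilic aryne carbon meta to OMe, so the siloxy carbon ends on the carbon ortho to OMe (C1-O peri to C8-OMe), and the bulk of unit B, which avoids the methoxy side, points the same way. Chemoselectivity against ene reaction, hydrogen transfer and [2+2] addition is helped by the fixed s-cis geometry and donor activation of the diene, slow addition of n-BuLi keeps butyl addition to the aryne, attack at silicon and benzylic deprotonation low, and the solvent is changed after a neutral wash because THF cannot reach the extrusion temperature and lithium salts are better absent at 200 °C.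

Step 12
Reactants: 19 1-(benzyloxy)-2,4-bis[4-(tert-butyldimethylsilyloxy)-5-methoxynaphthalen-1-yl]-8-methoxynaphthalene
Product: 20 4,4'-[4-(benzyloxy)-5-methoxynaphthalene-1,3-diyl]bis(8-methoxynaphthalen-1-ol)
Conditions: TBAF (2.5 equiv), AcOH (2.5 equiv), THF, 0 °C, Ar
Reagents that add atoms: none
Why: Fluoride-mediated cleavage of aryl silyl ethers, buffered with acetic acid so that the electron-rich naphtholates are protonated at once and are not exposed to oxidative coupling.

Step 13
Reactants: 20 4,4'-[4-(benzyloxy)-5-methoxynaphthalene-1,3-diyl]bis(8-methoxynaphthalen-1-ol)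
Product: 21 2,4-bis(4-hydroxy-5-methoxynaphthalen-1-yl)-8-methoxynaphthalen-1-ol (target)
Conditions: H2 (1 atm), 10% Pd/C, EtOAc-MeOH, rt
Reagents that add atoms: none
Why: Catalytic hydrogenolysis of the aryl benzyl ether at atmospheric pressure should leave the naphthalene rings and methyl ethers untouched.

## Compound list

1 | naphthalene-1,8-diol | Oc1cccc2cccc(O)c12 | starting material
2 | 8-methoxynaphthalen-1-ol | COc1cccc2cccc(O)c12 | intermediate
3 | 2,4-dibromo-8-methoxynaphthalen-1-ol | COc1cccc2c(Br)cc(Br)c(O)c12 | intermediate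
4 | benzyl bromide | BrCc1ccccc1 | starting material
5 | 1-(benzyloxy)-2,4-dibromo-8-methoxynaphthalene | COc1cccc2c(Br)cc(Br)c(OCc3ccccc3)c12 | intermediate
6 | 2-(1,4-dioxaspiro[4.5]dec-7-en-8-yl)-4,4,5,5-tetramethyl-1,3,2-dioxaborolane | CC1(C)OB(OC1(C)C)C1=CCC2(CC1)OCCO2 | starting material
7 | 8,8'-[4-(benzyloxy)-5-methoxynaphthalene-1,3-diyl]bis(1,4-dioxaspiro[4.5]dec-7-ene) | COc1cccc2c(C3=CCC4(CC3)OCCO4)cc(C3=CCC4(CC3)OCCO4)c(OCc3ccccc3)c12 | intermediate
8 | 4,4'-[4-(benzyloxy)-5-methoxynaphthalene-1,3-diyl]bis(cyclohex-3-en-1-one) | COc1cccc2c(C3=CCC(=O)CC3)cc(C3=CCC(=O)CC3)c(OCc3ccccc3)c12 | intermediate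
9 | 1-(benzyloxy)-2,4-bis[4-(tert-butyldimethylsilyloxy)cyclohexa-1,3-dien-1-yl]-8-methoxynaphthalene | COc1cccc2c(C3=CC=C(O[Si](C)(C)C(C)(C)C)CC3)cc(C3=CC=C(O[Si](C)(C)C(C)(C)C)CC3)c(OCc3ccccc3)c12 | intermediate
10 | 3-methoxyphenol | COc1cccc(O)c1 | starting material
11 | 1-methoxy-3-(methoxymethoxy)benzene | COCOc1cccc(OC)c1 | intermediate
12 | 2-lithio-1-methoxy-3-(methoxymethoxy)benzene | [Li]c1c(OC)cccc1OCOC | intermediate
13 | 2-iodo-1-methoxy-3-(methoxymethoxy)benzene | COCOc1cccc(OC)c1I | intermediate
14 | 2-iodo-3-methoxyphenol | COc1cccc(O)c1I | intermediate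
15 | 2-iodo-3-methoxyphenyl trifluoromethanesulfonate | COc1cccc(OS(=O)(=O)C(F)(F)F)c1I | intermediate
16 | 2-lithio-3-methoxyphenyl trifluoromethanesulfonate | [Li]c1c(OC)cccc1OS(=O)(=O)C(F)(F)F | intermediate
17 | 3-methoxybenzyne (1-methoxy-2,3-didehydrobenzene) | COC1=CC=CC#C1 | intermediate
18 | 1-(benzyloxy)-2,4-bis[4-(tert-butyldimethylsilyloxy)-5-methoxy-1,4-dihydro-1,4-ethanonaphthalen-1-yl]-8-methoxynaphthalene (mixture of diastereomers, bridgehead centres uncontrolled and lost in the same step) | COc1cccc2c(C34C=CC(O[Si](C)(C)C(C)(C)C)(CC3)c3c(OC)cccc34)cc(C34C=CC(O[Si](C)(C)C(C)(C)C)(CC3)c3c(OC)cccc34)c(OCc3ccccc3)c12 | intermediate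
19 | 1-(benzyloxy)-2,4-bis[4-(tert-butyldimethylsilyloxy)-5-methoxynaphthalen-1-yl]-8-methoxynaphthalene | COc1cccc2c(-c3ccc(O[Si](C)(C)C(C)(C)C)c4c(OC)cccc34)cc(-c3ccc(O[Si](C)(C)C(C)(C)C)c4c(OC)cccc34)c(OCc3ccccc3)c12 | intermediate
20 | 4,4'-[4-(benzyloxy)-5-methoxynaphthalene-1,3-diyl]bis(8-methoxynaphthalen-1-ol) | COc1cccc2c(-c3ccc(O)c4c(OC)cccc34)cc(-c3ccc(O)c4c(OC)cccc34)c(OCc3ccccc3)c12 | intermediate
21 | 2,4-bis(4-hydroxy-5-methoxynaphthalen-1-yl)-8-methoxynaphthalen-1-ol | COc1cccc2c(-c3cc(-c4ccc(O)c5c(OC)cccc45)c4cccc(OC)c4c3O)ccc(O)c12 | target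

## Step count and risks

Total step count: 13.
Longest linear sequence: 9 steps (steps 1 to 6, then 11 to 13, from 1). The aryne branch (steps 7 to 10) joins at step 11.

**Step 11.**
- What may go wrong: ene reaction or hydrogen transfer at the ring CH2 groups may aromatise a diene instead of annulating it. The reaction may stall after the first cycloaddition at the crowded site beside the benzyloxy group. The orientation of addition may leak, or ethylene extrusion may be sluggish.
- Fallback: give up ring construction and attach ready-made outer naphthalenes by cross-coupling. It sets out from 2 (with 5 as partner) and comes back at 19.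
- NBS (1 equiv, MeCN, -20 °C) should brominate 2 para to OH to give 4-bromo-8-methoxynaphthalen-1-ol F1.
- TBSCl and imidazole in DMF give [(4-bromo-8-methoxynaphthalen-1-yl)oxy](tert-butyl)dimethylsilane F2.
- Miyaura borylation (B2pin2, Pd(dppf)Cl2, KOAc, dioxane, 90 °C) gives tert-butyl{[8-methoxy-4-(4,4,5,5-tetramethyl-1,3,2-dioxaborolan-2-yl)naphthalen-1-yl]oxy}dimethylsilane F3.
- A twofold Suzuki-Miyaura coupling of this boronate (2.5 equiv) with 5 (Pd(OAc)2, SPhos, K3PO4, toluene-H2O, 90 °C) returns to 19. Partial loss of silyl groups under the basic coupling would only lead on to 20.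

**Step 6.**
- What may go wrong: enolisation may go towards C6 instead of C2, the dienol ethers may hydrolyse on isolation, or air may dehydrogenate the dienes to arenes.
- Fallback: replace the silyl dienol ethers by robust dienyl acetates and generate the aryne with fluoride instead of n-BuLi. It sets out from 8 and comes back at 20.
- Thermodynamic enol acetylation (isopropenyl acetate, cat. TsOH, reflux) should give [4-(benzyloxy)-5-methoxynaphthalene-1,3-diyl]bis(cyclohexa-1,3-diene-4,1-diyl) diacetate F4, which tolerates chromatography.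
- Commercial 3-methoxy-2-(trimethylsilyl)phenyl trifluoromethanesulfonate with CsF in MeCN-toluene at rt releases 17, which should give the twofold ethano-bridged cycloadduct diacetate F5.
- Heating in 1,2,4-trichlorobenzene at 200 °C expels ethylene to give [4-(benzyloxy)-5-methoxynaphthalene-1,3-diyl]bis(8-methoxynaphthalene-4,1-diyl) diacetate F6.
- K2CO3 in MeOH returns to 20. The acetoxy donor polarises the diene less, so the orientation would lean more on the steric bias of unit B.

**Step 2.**
- What may go wrong: bromination may spill into the anisole ring (C5 or C7), or the naphthol may be oxidised towards quinone-type material.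
- Fallback: set C2 by directed metalation and only C4 by electrophilic substitution. It sets out from 2 and comes back at 3.
- MOMCl and i-Pr2NEt give 1-methoxy-8-(methoxymethoxy)naphthalene F7.
- n-BuLi and TMEDA in Et2O at 0 °C should metalate ortho to the stronger OMOM director (the peri site is blocked) to give 2-lithio-8-methoxy-1-(methoxymethoxy)naphthalene F8.
- 1,2-Dibromoethane converts the aryllithium into 2-bromo-8-methoxy-1-(methoxymethoxy)naphthalene F9.
- Catalytic HCl in MeOH frees 2-bromo-8-methoxynaphthalen-1-ol F10, and NBS (1 equiv, MeCN, -20 °C) brominates the remaining para position to return to 3.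

Further compounds
F1 | step 11 | 4-bromo-8-methoxynaphthalen-1-ol | COc1cccc2c(Br)ccc(O)c12
F2 | step 11 | [(4-bromo-8-methoxynaphthalen-1-yl)oxy](tert-butyl)dimethylsilane | COc1cccc2c(Br)ccc(O[Si](C)(C)C(C)(C)C)c12
F3 | step 11 | tert-butyl{[8-methoxy-4-(4,4,5,5-tetramethyl-1,3,2-dioxaborolan-2-yl)naphthalen-1-yl]oxy}dimethylsilane | COc1cccc2c(B3OC(C)(C)C(C)(C)O3)ccc(O[Si](C)(C)C(C)(C)C)c12
F4 | step 6 | [4-(benzyloxy)-5-methoxynaphthalene-1,3-diyl]bis(cyclohexa-1,3-diene-4,1-diyl) diacetate | COc1cccc2c(C3=CC=C(OC(C)=O)CC3)cc(C3=CC=C(OC(C)=O)CC3)c(OCc3ccccc3)c12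
F5 | step 6 | twofold ethano-bridged cycloadduct diacetate (mixture of diastereomers) | COc1cccc2c(C34C=CC(OC(C)=O)(CC3)c3c(OC)cccc34)cc(C34C=CC(OC(C)=O)(CC3)c3c(OC)cccc34)c(OCc3ccccc3)c12
F6 | step 6 | [4-(benzyloxy)-5-methoxynaphthalene-1,3-diyl]bis(8-methoxynaphthalene-4,1-diyl) diacetate | COc1cccc2c(-c3ccc(OC(C)=O)c4c(OC)cccc34)cc(-c3ccc(OC(C)=O)c4c(OC)cccc34)c(OCc3ccccc3)c12
F7 | step 2 | 1-methoxy-8-(methoxymethoxy)naphthalene | COCOc1cccc2cccc(OC)c12
F8 | step 2 | 2-lithio-8-methoxy-1-(methoxymethoxy)naphthalene | [Li]c1ccc2cccc(OC)c2c1OCOC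
F9 | step 2 | 2-bromo-8-methoxy-1-(methoxymethoxy)naphthalene | COCOc1c(Br)ccc2cccc(OC)c12
F10 | step 2 | 2-bromo-8-methoxynaphthalen-1-ol | COc1cccc2ccc(Br)c(O)c12
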